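**Assumption:** the target has no stereocentre and no stereogenic double bond, so "single enantiomer" requires no stereocontrol; the racemic centre of aldol 12 and the E geometry of enone 13 are both erased later.

## Retrosynthetic overview
1. Target 17 ⇐ MOM ether 16 (acidic deprotection) ⇐ saturated ketone 14 (Wolff–Kishner) ⇐ enone 13 (C=C hydrogenation).
2. Key C–C bond (benzylic C1–C2 of the side chain): crossed aldol (Claisen–Schmidt) condensation of aryl aldehyde 6 (1 C) with icosan-2-one 11 (20 C), giving the full C21 chain.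
3. Aldehyde 6 ⇐ 2,4-dimethoxyphenol 3 (ortho-formylation, then MOM protection) ⇐ 2,4-dimethoxybenzaldehyde 1 (Baeyer–Villiger).
4. Ketone 11 ⇐ octadecyl Grignard from 1-bromooctadecane 7 + Weinreb amide 8.
5. No ring is formed; the benzene ring is carried through intact from 1.

## Route

Step 1
Reactants: 1 2,4-dimethoxybenzaldehyde
Product: 3 2,4-dimethoxyphenol, via 2,4-dimethoxyphenyl formate 2 (not isolated)
Conditions: mCPBA (1.3 equiv), CH2Cl2, 0 °C to rt; aq. NaHCO3 wash; then K2CO3 (0.2 equiv), MeOH, N2, rt; dilute HCl work-up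
Reagents that add atoms: mCPBA (3-chloroperoxybenzoic acid), O=C(OO)c1cccc(Cl)c1
Why: Baeyer–Villiger (Dakin-type) oxidation in which the electron-rich 2,4-dimethoxyphenyl group migrates in preference to hydride, and the resulting aryl formate is transesterified by methanol under catalytic base to free the phenol.

Step 2
Reactants: 3 2,4-dimethoxyphenol
Product: 5 2-hydroxy-3,5-dimethoxybenzaldehyde, via 2-(hydroxymethyl)-4,6-dimethoxyphenol 4 (not isolated)
Conditions: anhydrous MgCl2 (1.5 equiv), Et3N (3.75 equiv), paraformaldehyde (6–7 equiv), MeCN, reflux; 1 M HCl work-up (MgCl2 and Et3N are returned unchanged)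
Reagents that add atoms: paraformaldehyde (formaldehyde unit), C=O
Why: Casnati–Skattebøl magnesium-mediated ortho-formylation, in which the magnesium phenoxide delivers formaldehyde only to the single free ortho carbon and the salicyl alcohol salt is oxidised by a second formaldehyde through Oppenauer-type hydride transfer.

Step 3
Reactants: 5 2-hydroxy-3,5-dimethoxybenzaldehyde
Product: 6 3,5-dimethoxy-2-(methoxymethoxy)benzaldehyde
Conditions: MOMCl (1.5 equiv), K2CO3 (2.5 equiv), DMF, 0 °C to rt
Reagents that add atoms: chloromethyl methyl ether (MOMCl), COCCl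
Why: Williamson-type O-alkylation of the phenoxide; the MOM ether survives base, hydrogenation and Wolff–Kishner conditions and keeps the phenol from closing onto the later ketone as a chromanol.

Step 4
Reactants: 7 1-bromooctadecane; 8 N-methoxy-N-methylacetamide
Product: 11 icosan-2-one, via octadecylmagnesium bromide 9 (not isolated), via bromomagnesium 2-[methoxy(methyl)amino]icosan-2-olate 10 (not isolated)
Conditions: Mg turnings, I2 (crystal), THF, reflux; then 8, THF, 0 °C to rt; 1 M HCl quench
Reagents that add atoms: none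
Why: Grignard formation followed by Weinreb ketone synthesis, in which the chelated tetrahedral adduct does not collapse until work-up, so no tertiary alcohol forms.

Step 5
Reactants: 6 3,5-dimethoxy-2-(methoxymethoxy)benzaldehyde; 11 icosan-2-one (1.1 equiv)
Product: 13 (E)-1-[3,5-dimethoxy-2-(methoxymethoxy)phenyl]henicos-1-en-3-one, via aldol adduct 1-aryl-1-hydroxyhenicosan-3-one 12 (not isolated)
Conditions: KOH (0.5 equiv, 2 M aq.), EtOH/THF 2:1, 40 °C, 12–24 h
Reagents that add atoms: none
Why: Claisen–Schmidt crossed aldol condensation, in which the non-enolisable aldehyde is the only good acceptor, reversible hydroxide conditions funnel the methyl ketone through its methyl-side aldol, and E1cB dehydration gives the conjugated E-enone as the thermodynamic sink.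

Step 6
Reactants: 13 (E)-1-[3,5-dimethoxy-2-(methoxymethoxy)phenyl]henicos-1-en-3-one
Product: 14 1-[3,5-dimethoxy-2-(methoxymethoxy)phenyl]henicosan-3-one
Conditions: H2 (1 atm), 10% Pd/C, EtOAc, rt
Reagents that add atoms: none
Why: Heterogeneous catalytic hydrogenation reduces the conjugated C=C far faster than the dialkyl ketone, and the MOM and methyl ethers are inert on Pd/C in neutral EtOAc.

Step 7
Reactants: 14 1-[3,5-dimethoxy-2-(methoxymethoxy)phenyl]henicosan-3-one
Product: 16 1-henicosyl-3,5-dimethoxy-2-(methoxymethoxy)benzene, via henicosan-3-one hydrazone 15 (not isolated)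
Conditions: N2H4·H2O (8 equiv), KOH (4 equiv), diethylene glycol, 130 °C, 2 h; distil to 195–200 °C, 3 h
Reagents that add atoms: none
Why: Wolff–Kishner reduction (Huang-Minlon modification) of an unhindered dialkyl ketone, whose hydrazone loses N2 under hot KOH while the aryl ethers and the acetal are base-stable.

Step 8
Reactants: 16 1-henicosyl-3,5-dimethoxy-2-(methoxymethoxy)benzene
Product: 17 6-n-heneicosyl-2,4-dimethoxyphenol
Conditions: conc. HCl (cat.), MeOH/THF 2:1, 50 °C, under N2
Reagents that add atoms: none
Why: Acid-catalysed acetal exchange (MOM ether cleavage) in which methanol traps the methoxymethyl cation as dimethoxymethane, leaving the aryl methyl ethers and the alkyl chain untouched.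

## Compound list
1 | 2,4-dimethoxybenzaldehyde | COc1ccc(C=O)c(OC)c1 | starting material
2 | 2,4-dimethoxyphenyl formate (not isolated) | COc1ccc(OC=O)c(OC)c1 | intermediate
3 | 2,4-dimethoxyphenol | COc1ccc(O)c(OC)c1 | intermediate
4 | 2-(hydroxymethyl)-4,6-dimethoxyphenol (present as its magnesium phenoxide, not isolated) | COc1cc(CO)c(O)c(OC)c1 | intermediate
5 | 2-hydroxy-3,5-dimethoxybenzaldehyde | COc1cc(C=O)c(O)c(OC)c1 | intermediate
6 | 3,5-dimethoxy-2-(methoxymethoxy)benzaldehyde | COCOc1c(C=O)cc(OC)cc1OC | intermediate
7 | 1-bromooctadecane | CCCCCCCCCCCCCCCCCCBr | starting material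
8 | N-methoxy-N-methylacetamide | CON(C)C(C)=O | starting material
9 | octadecylmagnesium bromide (not isolated) | CCCCCCCCCCCCCCCCCC[Mg]Br | intermediate
10 | bromomagnesium 2-[methoxy(methyl)amino]icosan-2-olate (tetrahedral adduct, not isolated) | CCCCCCCCCCCCCCCCCCC(C)(O[Mg]Br)N(C)OC | intermediate
11 | icosan-2-one | CCCCCCCCCCCCCCCCCCC(C)=O | intermediate
12 | 1-hydroxy-1-[3,5-dimethoxy-2-(methoxymethoxy)phenyl]henicosan-3-one (racemic, not isolated) | CCCCCCCCCCCCCCCCCCC(=O)CC(O)c1cc(OC)cc(OC)c1OCOC | intermediate
13 | (E)-1-[3,5-dimethoxy-2-(methoxymethoxy)phenyl]henicos-1-en-3-one | CCCCCCCCCCCCCCCCCCC(=O)/C=C/c1cc(OC)cc(OC)c1OCOC | intermediate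
14 | 1-[3,5-dimethoxy-2-(methoxymethoxy)phenyl]henicosan-3-one | CCCCCCCCCCCCCCCCCCC(=O)CCc1cc(OC)cc(OC)c1OCOC | intermediate
15 | hydrazone of 14 (not isolated) | CCCCCCCCCCCCCCCCCCC(=NN)CCc1cc(OC)cc(OC)c1OCOC | intermediate
16 | 1-henicosyl-3,5-dimethoxy-2-(methoxymethoxy)benzene | CCCCCCCCCCCCCCCCCCCCCc1cc(OC)cc(OC)c1OCOC | intermediate
17 | 6-n-heneicosyl-2,4-dimethoxyphenol (achiral) | CCCCCCCCCCCCCCCCCCCCCc1cc(OC)cc(OC)c1O | target

## Summary
Total steps: 8. Longest linear sequence: 7 steps (1 → 3 → 5 → 6 → 13 → 14 → 16 → 17); ketone 11 is made in one step on the convergent branch.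

Steps most likely to fail:

**Step 2 (ortho-formylation).** The ortho-methoxy group can tie up magnesium and slow the reaction, and the electron-rich phenol is oxidation-prone. The fallback sets out from 3 and comes back at 5. Phenol 3 is heated with phenylboronic acid and paraformaldehyde (cat. propionic acid, toluene, Dean–Stark), where the boron template forces ortho-hydroxymethylation and gives 6,8-dimethoxy-2-phenyl-4H-1,3,2-benzodioxaborinine F1. Transesterification of this boronate with propane-1,3-diol releases salicyl alcohol 4, now isolated, and benzylic oxidation with activated MnO2 in CH2Cl2 returns to 5.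

**Step 5 (Claisen–Schmidt condensation).** Risks are slow reaction of the lipophilic, hindered partners, Michael addition of a second ketone to 13, and minor methylene-side condensation. The fallback sets out from 11 (with 6) and comes back at 13. Ketone 11 is deprotonated at the methyl group with LiN(iPr)2 in THF at −78 °C to give lithium icos-1-en-2-olate F2, which adds irreversibly to 6 to give aldol 12, now isolated and freed of any regioisomer by chromatography. Treatment with MsCl and Et3N in CH2Cl2 at 0 °C forms 1-[3,5-dimethoxy-2-(methoxymethoxy)phenyl]-3-oxohenicosyl methanesulfonate F3, which eliminates in the same flask on adding DBU to return to 13.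

**Step 7 (Wolff–Kishner).** Hot KOH at 200 °C may partly cleave an aryl ether, and the waxy substrate may react incompletely. The fallback sets out from 14 and comes back at 16. Ketone 14 is reduced with NaBH4 (THF/MeOH, 0 °C) to 1-[3,5-dimethoxy-2-(methoxymethoxy)phenyl]henicosan-3-ol F4. This alcohol is converted with NaH, CS2 and then MeI in THF into O-{1-[3,5-dimethoxy-2-(methoxymethoxy)phenyl]henicosan-3-yl} S-methyl carbonodithioate F5. Barton–McCombie deoxygenation of this xanthate with Bu3SnH and AIBN in refluxing toluene returns to 16 under neutral conditions.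

## Further compounds
F1 | step 2 | 6,8-dimethoxy-2-phenyl-4H-1,3,2-benzodioxaborinine | COc1cc2c(c(OC)c1)OB(c1ccccc1)OC2
F2 | step 5 | lithium icos-1-en-2-olate | C=C(O[Li])CCCCCCCCCCCCCCCCCC
F3 | step 5 | 1-[3,5-dimethoxy-2-(methoxymethoxy)phenyl]-3-oxohenicosyl methanesulfonate | CCCCCCCCCCCCCCCCCCC(=O)CC(OS(C)(=O)=O)c1cc(OC)cc(OC)c1OCOC
F4 | step 7 | 1-[3,5-dimethoxy-2-(methoxymethoxy)phenyl]henicosan-3-ol | CCCCCCCCCCCCCCCCCCC(O)CCc1cc(OC)cc(OC)c1OCOC
F5 | step 7 | O-{1-[3,5-dimethoxy-2-(methoxymethoxy)phenyl]henicosan-3-yl} S-methyl carbonodithioate | CCCCCCCCCCCCCCCCCCC(OC(=S)SC)CCc1cc(OC)cc(OC)c1OCOC
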